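The delta run holds 8.70 charges of D per charge of E, far more D than E, so I treat the loss of E, the limiting reagent, as nearly pseudo-first-order there and count every amount as a fraction of the E charged.

- delta: E 0.010 M; D 87 mM; run made earlier
- flask: E 0.010 M; time 2.0 min

- delta (time / s: X / %, E / %): 10.0: 56.6, 43.3; 15.0: 71.2, 28.9; 25.0: 85.8, 14.8

(scatter of a reading: 0.5 percentage points)

- the amount of D is what is sought; it is there from the start
- the analysis behind the earlier runs scatters by 0.5 percentage points, standard deviation
- a reading or a percentage of X counts all its forms, free or not

1. the concentration of D at which the part of the E that has reacted at 2.0 min is just 95%, in mM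

How fast does one charge of free D work? At 10.0 s the delta run has 43.3% of its E left, and taking free D as the charge less half the part used, I read 0.597 /min per charge of free D.

How much free D must the flask hold? Reaching 95% takes 3.00 e-folds of E, so dividing these by that rate and by 2.0 min gives 2.51 charges as the mean free D, the time-average of free D that the asked time demands.

How much must be charged to keep that mean? The time-mean used part of E is 0.683, which gives 3.19 charges if each E takes one D. But at 25.0 s the delta run shows a mean free D of 7.68, less than the 8.15 of one-for-one. As a reading, that is 1.84 D lost per E used, so I commit to 3.77 charges, or 37.7 mM.

The forecast says 40 mM, above my figure, and its ground is: “If X ties up D, nearly 2:1 at worst, the answer is about 37–40 mM”.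

The flask needs 43.3 mM, which is 4.33 charges, and the forecast stands within its margin.

    E + D → L + X (k = 1.10 /M/s)
    D + X ⇌ Q, settled at all times (K = 180 /M)
    D + L ⇌ G, settled at all times (K = 6200 /M)

In that flask the share of charged D still free goes from 74.6% at 0.200 min to 39.8% at 2.00 min, and my mean free D of 2.51 charges is 58.0% of the charge, between the two . Over the first 1.00 min, with 83.2% of E used, my mean free D scales to 2.99 charges, 69.1% of the charge, and at that moment 46.7% of the charged D is free.

The readings are calculated from invented constants.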